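**Retrosynthetic overview**
- The strategy rests on the 5,6-dihydro-2H-pyran-2-one ring (O1, C2=O, C3=C4, C5H2, C6). At the acetal oxidation level it is the [4+2] adduct of 1-methoxybutadiene and an aldehyde, and the Z C1'=C2' alkene next to C6 is carried as an alkyne.
- Endgame, read backwards: desilylation, C8' acetylation, lactol oxidation, acetal hydrolysis and semi-hydrogenation lead back to a C2'–C3' disconnection between the acetylide of the cycloadduct and a C3'–C10' terminal epoxide (C6' OTBS, C8' OTES).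
- The only ring is closed first, in step 2, by the chromium-catalysed hetero-Diels–Alder reaction of 3-(triisopropylsilyl)propynal, which forms C5–C6 and O1–C2 and sets C6.
- The epoxide comes from 3-phenylpropanal: two Brown allylborations (C8', then C6' anti), then an iodocarbonate cyclisation (C4' syn) and epoxide closure.

Key step: step 2

Assumption: ynals are taken to follow the facial preference that this chromium catalyst family shows with aliphatic aldehydes, so the complex from (1S,2R)-1-amino-2-indanol should give the (6S) adduct; if the sense proves opposite, the enantiomeric complex is used.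

Side-chain numbering: C1' at the ring to C10' at phenyl.

**Step 1**
Reactants: 1 (triisopropylsilyl)acetylene
Product: 3 3-(triisopropylsilyl)prop-2-ynal, via lithium (triisopropylsilyl)acetylide 2 (not isolated)
Conditions: n-BuLi, THF, −78 °C; DMF, −78 °C → rt; inverse quench into cold 10% aq. KH2PO4
Reagents that add atoms: N,N-dimethylformamide, CN(C)C=O
Why: Deprotonation of the terminal alkyne and formylation of the lithium acetylide with DMF is a standard route to ynals, and the buffered inverse quench releases the aldehyde from the lithium hemiaminolate without conjugate addition of the liberated amine.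

**Step 2**
Reactants: 3 3-(triisopropylsilyl)prop-2-ynal; 4 (E)-1-methoxybuta-1,3-diene
Product: 5 (2R,6S)-2-methoxy-6-[(triisopropylsilyl)ethynyl]-5,6-dihydro-2H-pyran (2,6-cis)
Conditions: CrCl(L) (3 mol %; L = dianion of the Schiff base from (1S,2R)-1-amino-2-indanol and 3-(1-adamantyl)-2-hydroxy-5-methylbenzaldehyde), 4 Å MS, neat, rt
Reagents that add atoms: none
Why: The trivalent chromium centre of CrCl(L) binds the ynal carbonyl, and the electron-rich diene 4 adds to the activated C=O in a concerted but asynchronous [4+2] hetero-Diels–Alder cycloaddition in which C5–C6 bonding runs ahead of O1–C2 bonding. The closest known reaction type is the enantioselective hetero-Diels–Alder reaction of 1-methoxybutadiene with aliphatic aldehydes and silyl ynals under tridentate Schiff base chromium chloride catalysts. The single ring (O1, C2, C3=C4, C5, C6) is closed by this intermolecular cycloaddition, the diene termini becoming C5 and C2 and its central bond becoming C3=C4. C6 is set by the aminoindanol-derived ligand, which should leave only one face of the bound aldehyde open, and C2 is set relative to C6 by the endo transition state, which places the methoxy and alkynyl groups cis. The step needs carbonyl-over-alkyne chemoselectivity and the normal regiochemistry, which Lewis-acid activation of the non-enolisable aldehyde, the bulky triisopropylsilyl cap on the alkyne and the polarisation of the diene by its methoxy group should secure.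

**Step 3**
Reactants: 5 (2R,6S)-2-methoxy-6-[(triisopropylsilyl)ethynyl]-5,6-dihydro-2H-pyran
Product: 6 (2R,6S)-6-ethynyl-2-methoxy-5,6-dihydro-2H-pyran
Conditions: Bu4NF, THF, 0 °C
Reagents that add atoms: none
Why: Fluoride-mediated protodesilylation of an alkynylsilane runs under basic conditions that leave the allylic acetal and both stereocentres untouched; the volatile product is kept in solution.

**Step 4**
Reactants: 7 3-phenylpropanal
Product: 9 (3R)-1-phenylhex-5-en-3-ol, via (3R)-1-phenylhex-5-en-3-yl diisopinocampheylborinate 8 (not isolated)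
Conditions: (−)-Ipc2BOMe (from (+)-α-pinene), allylMgBr, Et2O, 0 °C → rt; 7, −78 °C; then 3 M NaOH, 30% H2O2, rt
Reagents that add atoms: allylmagnesium bromide, C=CC[Mg]Br
Why: Brown asymmetric allylboration through a chair-like six-membered transition state, in which the isopinocampheyl groups of the (+)-α-pinene series direct the allyl group to the Si face of the aldehyde, should set C8' as R.

**Step 5**
Reactants: 9 (3R)-1-phenylhex-5-en-3-ol
Product: 10 triethyl{[(3R)-1-phenylhex-5-en-3-yl]oxy}silane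
Conditions: Et3SiCl, imidazole, CH2Cl2, 0 °C → rt
Reagents that add atoms: chlorotriethylsilane, CC[Si](Cl)(CC)CC
Why: Standard silylation of a secondary alcohol; the triethylsilyl group is chosen because mild acid can later remove it in the presence of tert-butyldimethylsilyl ethers.

**Step 6**
Reactants: 10 triethyl{[(3R)-1-phenylhex-5-en-3-yl]oxy}silane
Product: 12 (3R)-5-phenyl-3-[(triethylsilyl)oxy]pentanal, via secondary ozonide 11 (not isolated)
Conditions: O3, CH2Cl2, −78 °C; PPh3, −78 °C → rt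
Reagents that add atoms: ozone, [O-][O+]=O
Why: Ozonolysis of the terminal alkene with reductive work-up (Criegee mechanism) gives the aldehyde one carbon shorter without touching the silyl ether or the stereocentre.

**Step 7**
Reactants: 12 (3R)-5-phenyl-3-[(triethylsilyl)oxy]pentanal
Product: 14 (4R,6R)-8-phenyl-6-[(triethylsilyl)oxy]oct-1-en-4-ol, via (4R,6R)-8-phenyl-6-(triethylsilyloxy)oct-1-en-4-yl diisopinocampheylborinate 13 (not isolated)
Conditions: (+)-Ipc2BOMe (from (−)-α-pinene), allylMgBr, Et2O, 0 °C → rt; 12, −78 °C; then NaBO3·4H2O, THF–H2O, rt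
Reagents that add atoms: allylmagnesium bromide, C=CC[Mg]Br
Why: Brown asymmetric allylboration with the enantiomeric reagent adds allyl to the Re face of the β-silyloxy aldehyde under reagent control, setting C6' as R and thus anti to C8'; the mild perborate work-up avoids silyl migration.

**Step 8**
Reactants: 14 (4R,6R)-8-phenyl-6-[(triethylsilyl)oxy]oct-1-en-4-ol
Product: 15 tert-butyl (4R,6R)-8-phenyl-6-[(triethylsilyl)oxy]oct-1-en-4-yl carbonate
Conditions: Boc2O, DMAP, MeCN, rt
Reagents that add atoms: di-tert-butyl dicarbonate, CC(C)(C)OC(=O)OC(=O)OC(C)(C)C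
Why: DMAP-catalysed acylation with Boc2O under non-basic conditions gives the homoallylic tert-butyl carbonate needed for the cyclisation without 1,3-silyl migration.

**Step 9**
Reactants: 15 tert-butyl (4R,6R)-8-phenyl-6-[(triethylsilyl)oxy]oct-1-en-4-yl carbonate
Product: 16 (4S,6R)-4-(iodomethyl)-6-{(2R)-4-phenyl-2-[(triethylsilyl)oxy]butyl}-1,3-dioxan-2-one
Conditions: IBr, toluene, −85 °C
Reagents that add atoms: iodine monobromide, IBr
Why: Bartlett–Smith iodocarbonate cyclisation, in which IBr activates the alkene, the carbonate carbonyl oxygen attacks the internal carbon in a 6-exo mode with loss of the tert-butyl cation, and a chair-like transition state with both substituents equatorial should set C4' syn to C6' (4,6-cis).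

**Step 10**
Reactants: 16 (4S,6R)-4-(iodomethyl)-6-{(2R)-4-phenyl-2-[(triethylsilyl)oxy]butyl}-1,3-dioxan-2-one
Product: 18 (2R,4R)-1-[(2S)-oxiran-2-yl]-6-phenyl-4-[(triethylsilyl)oxy]hexan-2-ol, via iodo diol 17 (not isolated)
Conditions: K2CO3, MeOH, 0 °C → rt
Reagents that add atoms: none
Why: Methanolysis of the cyclic carbonate liberates an iodohydrin whose C4' alkoxide displaces the primary iodide (3-exo-tet Williamson closure), so the epoxide forms with the C4'–O bond and its configuration intact.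

**Step 11**
Reactants: 18 (2R,4R)-1-[(2S)-oxiran-2-yl]-6-phenyl-4-[(triethylsilyl)oxy]hexan-2-ol
Product: 19 (2S)-2-{(2R,4R)-2-[(tert-butyldimethylsilyl)oxy]-6-phenyl-4-[(triethylsilyl)oxy]hexyl}oxirane
Conditions: TBSCl, imidazole, DMF, rt
Reagents that add atoms: tert-butyldimethylsilyl chloride, CC(C)(C)[Si](C)(C)Cl
Why: Imidazole-promoted silylation protects the free C6' hydroxyl for the acetylide coupling, and the epoxide and the triethylsilyl ether are inert to these conditions.

**Step 12**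
Reactants: 6 (2R,6S)-6-ethynyl-2-methoxy-5,6-dihydro-2H-pyran; 19 (2S)-2-{(2R,4R)-2-[(tert-butyldimethylsilyl)oxy]-6-phenyl-4-[(triethylsilyl)oxy]hexyl}oxirane
Product: 21 (4R,6R,8R)-6-[(tert-butyldimethylsilyl)oxy]-1-[(2R,6S)-2-methoxy-5,6-dihydro-2H-pyran-6-yl]-10-phenyl-8-[(triethylsilyl)oxy]dec-1-yn-4-ol, via lithium acetylide 20 (not isolated)
Conditions: 6 (2 equiv), n-BuLi, THF, −78 °C; 19, then BF3·OEt2 dropwise, −78 °C
Reagents that add atoms: none
Why: Yamaguchi–Hirao alkynylation, in which the lithium acetylide and the BF3-activated terminal epoxide react by SN2 attack at the unhindered C3', forming C2'–C3' and leaving the C4' configuration untouched because its C–O bond is not broken.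

**Step 13**
Reactants: 21 (4R,6R,8R)-6-[(tert-butyldimethylsilyl)oxy]-1-[(2R,6S)-2-methoxy-5,6-dihydro-2H-pyran-6-yl]-10-phenyl-8-[(triethylsilyl)oxy]dec-1-yn-4-ol
Product: 22 (2R,6S)-6-{(4R,6S,8R)-4,6-bis[(tert-butyldimethylsilyl)oxy]-10-phenyl-8-[(triethylsilyl)oxy]dec-1-yn-1-yl}-2-methoxy-5,6-dihydro-2H-pyran
Conditions: TBSCl, imidazole, DMAP (cat.), DMF, rt → 40 °C
Reagents that add atoms: tert-butyldimethylsilyl chloride, CC(C)(C)[Si](C)(C)Cl
Why: Silylation with the chlorosilane and imidazole protects C4'–OH without a Lewis-acidic silyl triflate that could ionise the allylic acetal (the C6' descriptor changes to S only through the priority rules).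

**Step 14**
Reactants: 22 (2R,6S)-6-{(4R,6S,8R)-4,6-bis[(tert-butyldimethylsilyl)oxy]-10-phenyl-8-[(triethylsilyl)oxy]dec-1-yn-1-yl}-2-methoxy-5,6-dihydro-2H-pyran
Product: 23 (2R,6S)-6-{(1Z,4R,6S,8R)-4,6-bis[(tert-butyldimethylsilyl)oxy]-10-phenyl-8-[(triethylsilyl)oxy]dec-1-en-1-yl}-2-methoxy-5,6-dihydro-2H-pyran
Conditions: H2 (1 atm), Pd/CaCO3 poisoned with Pb(OAc)2, quinoline, EtOAc, rt
Reagents that add atoms: none
Why: Lindlar semi-hydrogenation delivers H2 syn to the alkyne on the lead-poisoned palladium surface and should stop at the Z alkene, the quinoline additive suppressing over-reduction and leaving the ring alkene untouched.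

**Step 15**
Reactants: 23 (2R,6S)-6-{(1Z,4R,6S,8R)-4,6-bis[(tert-butyldimethylsilyl)oxy]-10-phenyl-8-[(triethylsilyl)oxy]dec-1-en-1-yl}-2-methoxy-5,6-dihydro-2H-pyran
Product: 24 (6S)-6-{(1Z,4R,6S,8R)-4,6-bis[(tert-butyldimethylsilyl)oxy]-8-hydroxy-10-phenyldec-1-en-1-yl}-5,6-dihydro-2H-pyran-2-ol (lactol, both C2 epimers)
Conditions: AcOH–THF–H2O (3:1:1), rt
Reagents that add atoms: water, O
Why: Mild aqueous acid hydrolyses the allylic methyl acetal through its allyl-stabilised oxocarbenium ion and at the same time cleaves the labile triethylsilyl ether, while the two secondary tert-butyldimethylsilyl ethers should survive; C2 becomes an inconsequential anomeric mixture.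

**Step 16**
Reactants: 24 (6S)-6-{(1Z,4R,6S,8R)-4,6-bis[(tert-butyldimethylsilyl)oxy]-8-hydroxy-10-phenyldec-1-en-1-yl}-5,6-dihydro-2H-pyran-2-ol
Product: 25 (6S)-6-{(1Z,4R,6S,8R)-4,6-bis[(tert-butyldimethylsilyl)oxy]-8-hydroxy-10-phenyldec-1-en-1-yl}-5,6-dihydro-2H-pyran-2-one
Conditions: MnO2 (activated, excess), CH2Cl2, rt
Reagents that add atoms: none
Why: Activated MnO2 oxidises allylic alcohols, here the allylic hemiacetal, selectively to the α,β-unsaturated lactone and should leave the isolated secondary C8' alcohol untouched.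

**Step 17**
Reactants: 25 (6S)-6-{(1Z,4R,6S,8R)-4,6-bis[(tert-butyldimethylsilyl)oxy]-8-hydroxy-10-phenyldec-1-en-1-yl}-5,6-dihydro-2H-pyran-2-one
Product: 26 (3R,5S,7R,9Z)-5,7-bis[(tert-butyldimethylsilyl)oxy]-10-[(2S)-6-oxo-3,6-dihydro-2H-pyran-2-yl]-1-phenyldec-9-en-3-yl acetate
Conditions: Ac2O, pyridine, DMAP (cat.), CH2Cl2, 0 °C → rt
Reagents that add atoms: acetic anhydride, CC(=O)OC(C)=O
Why: DMAP-catalysed acetylation of the only free hydroxyl group installs the C8' acetate, and the unsaturated lactone tolerates these mild conditions.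

**Step 18**
Reactants: 26 (3R,5S,7R,9Z)-5,7-bis[(tert-butyldimethylsilyl)oxy]-10-[(2S)-6-oxo-3,6-dihydro-2H-pyran-2-yl]-1-phenyldec-9-en-3-yl acetate
Product: 27 (3R,5R,7R,9Z)-5,7-dihydroxy-10-[(2S)-6-oxo-3,6-dihydro-2H-pyran-2-yl]-1-phenyldec-9-en-3-yl acetate (CNP0264384.1)
Conditions: 48% aq. HF, MeCN, 0 °C → rt
Reagents that add atoms: none
Why: Acidic fluoride cleaves both secondary silyl ethers under conditions that avoid the acyl migration, lactone opening and conjugate addition a basic fluoride source could cause.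

**Compound list**
1 | (triisopropylsilyl)acetylene | CC(C)[Si](C#C)(C(C)C)C(C)C | starting material
2 | lithium (triisopropylsilyl)acetylide | [Li]C#C[Si](C(C)C)(C(C)C)C(C)C | intermediate
3 | 3-(triisopropylsilyl)prop-2-ynal | CC(C)[Si](C(C)C)(C(C)C)C#CC=O | intermediate
4 | (E)-1-methoxybuta-1,3-diene | CO/C=C/C=C | starting material
5 | (2R,6S)-2-methoxy-6-[(triisopropylsilyl)ethynyl]-5,6-dihydro-2H-pyran (2,6-cis) | CC(C)[Si](C(C)C)(C(C)C)C#C[C@@H]1CC=C[C@H](OC)O1 | intermediate
6 | (2R,6S)-6-ethynyl-2-methoxy-5,6-dihydro-2H-pyran | C#C[C@@H]1CC=C[C@H](OC)O1 | intermediate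
7 | 3-phenylpropanal | O=CCCc1ccccc1 | starting material
8 | (3R)-1-phenylhex-5-en-3-yl diisopinocampheylborinate ((+)-α-pinene series) | C=CC[C@@H](CCc1ccccc1)OB([C@@H]1C[C@@H]2C[C@H]([C@H]1C)C2(C)C)[C@@H]1C[C@@H]2C[C@H]([C@H]1C)C2(C)C | intermediate
9 | (3R)-1-phenylhex-5-en-3-ol | O[C@H](CCc1ccccc1)CC=C | intermediate
10 | triethyl{[(3R)-1-phenylhex-5-en-3-yl]oxy}silane | CC[Si](CC)(CC)O[C@H](CCc1ccccc1)CC=C | intermediate
11 | 3-{(2R)-4-phenyl-2-[(triethylsilyl)oxy]butyl}-1,2,4-trioxolane (secondary ozonide, both C3 epimers) | CC[Si](CC)(CC)O[C@H](CCc1ccccc1)CC1OCOO1 | intermediate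
12 | (3R)-5-phenyl-3-[(triethylsilyl)oxy]pentanal | CC[Si](CC)(CC)O[C@H](CCc1ccccc1)CC=O | intermediate
13 | (4R,6R)-8-phenyl-6-[(triethylsilyl)oxy]oct-1-en-4-yl diisopinocampheylborinate ((−)-α-pinene series) | CC[Si](CC)(CC)O[C@H](CCc1ccccc1)C[C@@H](CC=C)OB([C@H]1C[C@H]2C[C@@H]([C@@H]1C)C2(C)C)[C@H]1C[C@H]2C[C@@H]([C@@H]1C)C2(C)C | intermediate
14 | (4R,6R)-8-phenyl-6-[(triethylsilyl)oxy]oct-1-en-4-ol | CC[Si](CC)(CC)O[C@H](CCc1ccccc1)C[C@H](O)CC=C | intermediate
15 | tert-butyl (4R,6R)-8-phenyl-6-[(triethylsilyl)oxy]oct-1-en-4-yl carbonate | CC[Si](CC)(CC)O[C@H](CCc1ccccc1)C[C@H](OC(=O)OC(C)(C)C)CC=C | intermediate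
16 | (4S,6R)-4-(iodomethyl)-6-{(2R)-4-phenyl-2-[(triethylsilyl)oxy]butyl}-1,3-dioxan-2-one | CC[Si](CC)(CC)O[C@H](CCc1ccccc1)C[C@H]1C[C@@H](CI)OC(=O)O1 | intermediate
17 | (2S,4R,6R)-1-iodo-8-phenyl-6-[(triethylsilyl)oxy]octane-2,4-diol | CC[Si](CC)(CC)O[C@H](CCc1ccccc1)C[C@H](O)C[C@H](O)CI | intermediate
18 | (2R,4R)-1-[(2S)-oxiran-2-yl]-6-phenyl-4-[(triethylsilyl)oxy]hexan-2-ol | CC[Si](CC)(CC)O[C@H](CCc1ccccc1)C[C@H](O)C[C@H]1CO1 | intermediate
19 | (2S)-2-{(2R,4R)-2-[(tert-butyldimethylsilyl)oxy]-6-phenyl-4-[(triethylsilyl)oxy]hexyl}oxirane | CC[Si](CC)(CC)O[C@H](CCc1ccccc1)C[C@H](O[Si](C)(C)C(C)(C)C)C[C@H]1CO1 | intermediate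
20 | lithium acetylide of 6, {[(2R,6S)-2-methoxy-5,6-dihydro-2H-pyran-6-yl]ethynyl}lithium | [Li]C#C[C@@H]1CC=C[C@H](OC)O1 | intermediate
21 | (4R,6R,8R)-6-[(tert-butyldimethylsilyl)oxy]-1-[(2R,6S)-2-methoxy-5,6-dihydro-2H-pyran-6-yl]-10-phenyl-8-[(triethylsilyl)oxy]dec-1-yn-4-ol | CC[Si](CC)(CC)O[C@H](CCc1ccccc1)C[C@H](O[Si](C)(C)C(C)(C)C)C[C@H](O)CC#C[C@@H]1CC=C[C@H](OC)O1 | intermediate
22 | (2R,6S)-6-{(4R,6S,8R)-4,6-bis[(tert-butyldimethylsilyl)oxy]-10-phenyl-8-[(triethylsilyl)oxy]dec-1-yn-1-yl}-2-methoxy-5,6-dihydro-2H-pyran | CC[Si](CC)(CC)O[C@H](CCc1ccccc1)C[C@H](O[Si](C)(C)C(C)(C)C)C[C@H](O[Si](C)(C)C(C)(C)C)CC#C[C@@H]1CC=C[C@H](OC)O1 | intermediate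
23 | (2R,6S)-6-{(1Z,4R,6S,8R)-4,6-bis[(tert-butyldimethylsilyl)oxy]-10-phenyl-8-[(triethylsilyl)oxy]dec-1-en-1-yl}-2-methoxy-5,6-dihydro-2H-pyran | CC[Si](CC)(CC)O[C@H](CCc1ccccc1)C[C@H](O[Si](C)(C)C(C)(C)C)C[C@H](O[Si](C)(C)C(C)(C)C)C/C=C\[C@@H]1CC=C[C@H](OC)O1 | intermediate
24 | (6S)-6-{(1Z,4R,6S,8R)-4,6-bis[(tert-butyldimethylsilyl)oxy]-8-hydroxy-10-phenyldec-1-en-1-yl}-5,6-dihydro-2H-pyran-2-ol (both C2 epimers) | O[C@H](CCc1ccccc1)C[C@H](O[Si](C)(C)C(C)(C)C)C[C@H](O[Si](C)(C)C(C)(C)C)C/C=C\[C@@H]1CC=CC(O)O1 | intermediate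
25 | (6S)-6-{(1Z,4R,6S,8R)-4,6-bis[(tert-butyldimethylsilyl)oxy]-8-hydroxy-10-phenyldec-1-en-1-yl}-5,6-dihydro-2H-pyran-2-one | O[C@H](CCc1ccccc1)C[C@H](O[Si](C)(C)C(C)(C)C)C[C@H](O[Si](C)(C)C(C)(C)C)C/C=C\[C@@H]1CC=CC(=O)O1 | intermediate
26 | (3R,5S,7R,9Z)-5,7-bis[(tert-butyldimethylsilyl)oxy]-10-[(2S)-6-oxo-3,6-dihydro-2H-pyran-2-yl]-1-phenyldec-9-en-3-yl acetate | CC(=O)O[C@H](CCc1ccccc1)C[C@H](O[Si](C)(C)C(C)(C)C)C[C@H](O[Si](C)(C)C(C)(C)C)C/C=C\[C@@H]1CC=CC(=O)O1 | intermediate
27 | (3R,5R,7R,9Z)-5,7-dihydroxy-10-[(2S)-6-oxo-3,6-dihydro-2H-pyran-2-yl]-1-phenyldec-9-en-3-yl acetate | CC(=O)O[C@H](CCc1ccccc1)C[C@H](O)C[C@H](O)C/C=C\[C@@H]1CC=CC(=O)O1 | target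

**Totals**
Total step count: 18. Longest linear sequence: 15 steps (steps 4–18, from 3-phenylpropanal).

**Steps most likely to fail**

Step 2. The catalyst may discriminate the two faces of the small, linear ynal poorly, or the diene may oligomerise before cycloaddition is complete. The fallback sets out from 3 and builds the ring by allylboration and ring-closing metathesis. Brown allylboration of 3 with the reagent from (−)-Ipc2BOMe and allylMgBr (Et2O, −78 °C; NaBO3·4H2O) should give (3S)-1-(triisopropylsilyl)hex-5-en-1-yn-3-ol F1. Acetal exchange with 3,3-dimethoxyprop-1-ene (PPTS, toluene) should give the mixed acetal triisopropyl{(3S)-3-[(1-methoxyprop-2-en-1-yl)oxy]hex-5-en-1-yn-1-yl}silane F2. Ring-closing metathesis with the second-generation Grubbs catalyst RuCl2(=CHPh)(PCy3)(H2IMes) in CH2Cl2 at 40 °C should close the dihydropyran. This gives 5 together with its C2 epimer (2S,6S)-2-methoxy-6-[(triisopropylsilyl)ethynyl]-5,6-dihydro-2H-pyran F3, which is separated by chromatography, re-equilibrated (PPTS, MeOH) and recycled. The fallback comes back to the route at 5.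

Step 12. BF3·OEt2 may ionise the allylic methyl acetal of the acetylide partner, leading to substitution or decomposition at C2 in competition with epoxide opening. The fallback sets out from 19 and moves the cycloaddition behind the coupling, so that no acetal meets the Lewis acid. Opening of 19 with lithium (trimethylsilyl)acetylide and BF3·OEt2 (THF, −78 °C) should give (4R,6R,8R)-6-[(tert-butyldimethylsilyl)oxy]-10-phenyl-8-[(triethylsilyl)oxy]-1-(trimethylsilyl)dec-1-yn-4-ol F4. Silylation (TBSCl, imidazole, DMF) should give (4R,6S,8R)-4,6-bis[(tert-butyldimethylsilyl)oxy]-10-phenyl-8-[(triethylsilyl)oxy]-1-(trimethylsilyl)dec-1-yne F5. K2CO3 in MeOH should remove the alkynyl silane to give (4R,6S,8R)-4,6-bis[(tert-butyldimethylsilyl)oxy]-10-phenyl-8-[(triethylsilyl)oxy]dec-1-yne F6. Formylation (n-BuLi, then DMF, buffered quench) should give (5R,7S,9R)-5,7-bis[(tert-butyldimethylsilyl)oxy]-11-phenyl-9-[(triethylsilyl)oxy]undec-2-ynal F7. The hetero-Diels–Alder reaction of F7 with 4 under CrCl(L), as in step 2, should then give 22, where the fallback comes back to the route.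

Step 15. The lactol may open to the hydroxy enal and isomerise at the enal double bond so that it no longer closes, the triethylsilyl ether may cleave incompletely, or tert-butyldimethylsilyl groups may be lost. The fallback sets out from 23 and avoids the free lactol. Selective cleavage of the triethylsilyl ether with HF·pyridine buffered with pyridine (THF, 0 °C) should give (3R,5S,7R,9Z)-5,7-bis[(tert-butyldimethylsilyl)oxy]-10-[(2R,6S)-2-methoxy-5,6-dihydro-2H-pyran-6-yl]-1-phenyldec-9-en-3-ol F8. Acetylation (Ac2O, pyridine, DMAP) should give (3R,5S,7R,9Z)-5,7-bis[(tert-butyldimethylsilyl)oxy]-10-[(2R,6S)-2-methoxy-5,6-dihydro-2H-pyran-6-yl]-1-phenyldec-9-en-3-yl acetate F9. Direct oxidation of the cyclic allylic acetal with pyridinium chlorochromate [C5H5NH][CrO3Cl] (NaOAc, CH2Cl2) should then give 26, where the fallback comes back to the route.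

**Further compounds**
F1 | step 2 | (3S)-1-(triisopropylsilyl)hex-5-en-1-yn-3-ol | CC(C)[Si](C(C)C)(C(C)C)C#C[C@@H](O)CC=C
F2 | step 2 | triisopropyl{(3S)-3-[(1-methoxyprop-2-en-1-yl)oxy]hex-5-en-1-yn-1-yl}silane (both acetal epimers) | CC(C)[Si](C(C)C)(C(C)C)C#C[C@H](CC=C)OC(OC)C=C
F3 | step 2 | (2S,6S)-2-methoxy-6-[(triisopropylsilyl)ethynyl]-5,6-dihydro-2H-pyran (2,6-trans) | CC(C)[Si](C(C)C)(C(C)C)C#C[C@@H]1CC=C[C@@H](OC)O1
F4 | step 12 | (4R,6R,8R)-6-[(tert-butyldimethylsilyl)oxy]-10-phenyl-8-[(triethylsilyl)oxy]-1-(trimethylsilyl)dec-1-yn-4-ol | CC[Si](CC)(CC)O[C@H](CCc1ccccc1)C[C@H](O[Si](C)(C)C(C)(C)C)C[C@H](O)CC#C[Si](C)(C)C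
F5 | step 12 | (4R,6S,8R)-4,6-bis[(tert-butyldimethylsilyl)oxy]-10-phenyl-8-[(triethylsilyl)oxy]-1-(trimethylsilyl)dec-1-yne | CC[Si](CC)(CC)O[C@H](CCc1ccccc1)C[C@H](O[Si](C)(C)C(C)(C)C)C[C@H](O[Si](C)(C)C(C)(C)C)CC#C[Si](C)(C)C
F6 | step 12 | (4R,6S,8R)-4,6-bis[(tert-butyldimethylsilyl)oxy]-10-phenyl-8-[(triethylsilyl)oxy]dec-1-yne | CC[Si](CC)(CC)O[C@H](CCc1ccccc1)C[C@H](O[Si](C)(C)C(C)(C)C)C[C@H](O[Si](C)(C)C(C)(C)C)CC#C
F7 | step 12 | (5R,7S,9R)-5,7-bis[(tert-butyldimethylsilyl)oxy]-11-phenyl-9-[(triethylsilyl)oxy]undec-2-ynal | CC[Si](CC)(CC)O[C@H](CCc1ccccc1)C[C@H](O[Si](C)(C)C(C)(C)C)C[C@H](O[Si](C)(C)C(C)(C)C)CC#CC=O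
F8 | step 15 | (3R,5S,7R,9Z)-5,7-bis[(tert-butyldimethylsilyl)oxy]-10-[(2R,6S)-2-methoxy-5,6-dihydro-2H-pyran-6-yl]-1-phenyldec-9-en-3-ol | O[C@H](CCc1ccccc1)C[C@H](O[Si](C)(C)C(C)(C)C)C[C@H](O[Si](C)(C)C(C)(C)C)C/C=C\[C@@H]1CC=C[C@H](OC)O1
F9 | step 15 | (3R,5S,7R,9Z)-5,7-bis[(tert-butyldimethylsilyl)oxy]-10-[(2R,6S)-2-methoxy-5,6-dihydro-2H-pyran-6-yl]-1-phenyldec-9-en-3-yl acetate | CC(=O)O[C@H](CCc1ccccc1)C[C@H](O[Si](C)(C)C(C)(C)C)C[C@H](O[Si](C)(C)C(C)(C)C)C/C=C\[C@@H]1CC=C[C@H](OC)O1
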